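Late times are not asked here: up to 40 min, follow the fraction of partner left in this flask, not the target made.

substrate 0.050 M; partner 0.0550 M; scavenger 0.0750 M; free catalyst 10 mM; time 40 min

    partner + free catalyst ⇌ catalyst intermediate A (K1 = 7.69 /M, k1 = 0.0477 /M/s)
    catalyst intermediate A → released group + catalyst intermediate B (k2 = 0.00422 /s)
    substrate + catalyst intermediate B → catalyst intermediate C (k3 = 0.137 /M/s)
    catalyst intermediate C → free catalyst + target (k4 = 0.0266 /s)
    partner + released group ⇌ idle adduct, settled at all times (K5 = 5400 /M)
    scavenger + released group → scavenged by-product (k6 = 0.398 /M/s)

- part of the substrate that has reacted at 40 min
- share of the unused partner that is free and not bound as idle adduct, at 40 min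

- amounts and yields of released group count idle adduct too
- run time (flask): 40 min

Here is my reckoning. Partner binds free catalyst with rate constant 0.0477 /M/s. Catalyst intermediate A then falls back with 0.00620 /s, the rate constant over the equilibrium constant, or moves on with 0.00422 /s. So 40.5% of bindings go forward.

Now assume each intermediate is used as fast as it is made. On the charge, you get 0.252 of catalyst intermediate A per free catalyst. Per catalyst intermediate A, you get 0.616 of catalyst intermediate B and 0.159 of catalyst intermediate C. That leaves 69.1% of the catalyst free, and I hold this share through the run.

Each turnover takes one partner. The released group takes a second into idle adduct, because its binding constant times the charged partner is 300, far above one. So [partner] decays with 0.0160 /min: two partners, times the forward share, times the binding rate constant, times [free catalyst]. This partner decay constant, a pseudo-first-order constant, is the fraction of the remaining partner lost per minute. It gives partner a half-life of 43.3 min. The intermediates' half-lives by their onward steps are 2.7 min, 1.7 min and 0.43 min, far shorter, which supports the assumption. Adduct leaks to scavenger with 0.00603 /min at the charged partner, slower than the partner decay, and as a first reckoning up to 40 min I neglect it.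

After 40 min, the fraction left is 52.7%. Target is the lost partner over two, so I expect 26.0% of the substrate reacted. With that leak neglected, adduct equals turnover, so I expect 69.0% of the unused partner free.

The forecast takes “the partner-binding step as the slow part of the catalytic cycle”. It gives 27% reacted, from 22% to 33%, and 69% free, from 61% to 77%.

The flask gives 25.4% reacted and 72.3% free, inside both forecast ranges. So at 40 min this flask is still mid-run, and it holds 0.0112 M of idle adduct against 0.00236 M of scavenged by-product. The partner decay constant also gives 72.6% of partner left at 20.0 min, where the flask has 71.3%. At the end the flask has 53%.

Now take the neighbour flask with 0.20 M of substrate. Catalyst intermediate B is used faster there, so my reckoning puts free catalyst at 75.2% and the constant at 0.0174 /min. That leaves 49.8% of partner and 6.90% of substrate reacted. The simulation of that neighbour gives 51% and 7.07%.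

Its constants were chosen freely, and the outcome is calculated.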